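## The problem

Compound 19 is a diaryl ether without any stereocentre, so the task is purely one of placing five bromines and three hydroxyls correctly on twelve ring carbons. Positions are written a1 to a6 on ring A (a1 C–OH, a2 C–H, a3 C–Br, a4 C–OH, a5 C–Br, a6 C–O-aryl) and b1 to b6 on ring B (b1 C–O-aryl, b2 C–H, b3 C–Br, b4 C–OH, b5 C–Br, b6 C–Br). The rings are joined only through the oxygen between a6 and b1, which is flanked by the a1 hydroxyl and the a5 bromine on one side and by the b6 bromine on the other; such crowding slows copper- or palladium-mediated etherification, which would in addition have to spare five C–Br bonds. Four bromines (a3, a5, b3, b5) lie ortho to a hydroxyl and can be placed by phenol-directed electrophilic bromination. The fifth, at b6, is meta to the b4 hydroxyl and ortho only to the ether oxygen, so no phenol can direct it. Ring A is a hydroquinone that brominating agents oxidise to a quinone, so its oxygens must stay masked to the end, and the aryl bromides exclude hydrogenolysis and alkyllithium reagents once they are in place. The enabling feature is that b1 and b6 are neighbours and that b6 in turn adjoins the brominated b5: an aryne spanning b1 and b6, polarised by the b5 bromine, can take up the ring A phenoxide at b1 and a bromine atom at b6 in one operation.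

## Retrosynthesis

19 ⇒ 18. The two O–CH3 bonds at a1 and a4 are cut last. Keeping ring A as its dimethyl ether through every brominating and basic step avoids quinone formation, and 18 differs from 19 only by these two methyl groups. The forward step needs a Lewis acid that leaves the diaryl ether and the C–Br bonds alone.

18 ⇒ 17. The b3–Br bond is cut. In phenol 17, b3 is the only free position ortho or para to the b4 hydroxyl, so this bromine can be placed late by the phenol itself. Carrying it through the aryne step instead would put a ring hydrogen beside a bromine in the aryne precursor, where an amide base could remove it.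

17 ⇒ 16. The benzyl–oxygen bond at b4 is cut. This protecting group must differ from the ring A methyl ethers so that the b4 hydroxyl can be freed alone, and it must survive fluoride and an aryl anion. Benzyl meets both needs and can be removed by BCl3 without hydrogen.

16 ⇒ 8 + 11 + 12 (key disconnection). The O–b1 and b6–Br bonds are cut together. Three neighbouring cuts were weighed against this one:
- Ullmann coupling of 11 with a 1-halo-2,3-dibromoarene would have to select among several C–halogen bonds at a hindered site.
- Nucleophilic aromatic substitution finds no activating group on ring B.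
- Making the ether first and brominating b6 afterwards fails because b6 cannot be addressed.

The precursors are far simpler: silylaryl triflate 8 carries only one bromine, phenol 11 is one step from a purchased phenol, and 12 is a bulk reagent. The forward reaction asks that fluoride turn 8 into aryne 14, that phenoxide 13 add at b1 and not at b6, and that aryl anion 15 take bromine from 12 faster than it loses bromide from b5.

11 ⇒ 9. The a3–Br and a5–Br bonds are cut. In 2,5-dimethoxyphenol 9 the positions para and ortho to the hydroxyl are each activated by a second oxygen, so dibromination should deliver the ring A pattern in one step.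

8 ⇒ 7 ⇒ 6 ⇒ 4 ⇒ 3 ⇒ 1 + 2. The triflate comes from phenol 7, and its C–Si bond from carbamate-directed ortho-metalation of 4 through aryllithium 5 to 6. The bromine that becomes b5 is already present in 2-bromoresorcinol 1, between the two oxygens. One hydroxyl of 1 is benzylated with 2; the other becomes the carbamate and finally the triflate. The forward sequence asks for a base that lithiates beside the carbamate without touching the bromine, which points to a lithium amide with in situ silyl trapping.

## Roads not taken

Alternative 1: The cut runs through ring B at b2–b3 and b5–b6. Dimethyl 3-oxopentanedioate A3 would supply b3, b4 and b5 together with the phenol oxygen. The aryloxy enaminone keto ester A2 would bring b6, b1 and b2, with the ether oxygen of 11 already on the future b1. Base would join them by addition–elimination at the enamine carbon and Knoevenagel condensation at the keto group, closing ring B as the phenol triester A1.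
- Merits: the hindered ether bond is made as an alkyl-type C–O bond before any arene exists, every ring B position is fixed by the skeleton, and condensations of this kind are established.
- Weak points: A1 has carbon where 19 has bromine at b3, b5 and b6, so three esters must be hydrolysed and each carboxyl group exchanged for bromine. The two carboxyl groups flanking the hydroxyl can undergo ipso bromodecarboxylation. The b6 carboxyl is meta to it and would need a radical Hunsdiecker-type exchange on an electron-rich phenolic ring, which is the same hard bromine in a worse form. A2 also has to be made from 11 in several steps.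
- Comparison: the ring-forming step here stands on firmer precedent than step 7 and raises no regiochemical question. Against that, the chosen plan forms the b6–Br bond directly and reaches 19 in three steps after the key step, where this road needs a longer series of functional-group exchanges.

Alternative 2: Here ring A is built instead, by cutting a3–a4. Ring A is traced to the racemic 4-methoxy-4-vinylcyclobutenone A5, which already carries the complete ring B as an aryloxy group derived from 2,3,5-tribromo-4-methoxyphenol A6. Heating A5 should trigger 4π electrocyclic ring opening, 6π electrocyclic closure and tautomerisation to the phenol A4.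
- Merits: the key step needs no reagent and is a well-established type. A4 is a hydroquinone methylated at a1 and free at a4, so the free hydroxyl directs both ring A bromines in one dibromination, and two demethylations finish.
- Weak points: the road does not make the b6–Br bond. It assumes it in A6, whose bromine meta to oxygen is no easier to place than in 19. The approach to the key step is also long, because the hindered, weakly nucleophilic phenoxide of A6 has to be joined to a four-carbon ring before vinyl addition and O-methylation can build A5.
- Comparison: in the certainty of its key step and the cleanness of the ring A bromination this road is better. The chosen plan sets against it that it creates the b6–Br bond in the same operation as the ether bond, starting from 2-bromoresorcinol 1, whereas here the problem is only moved into a starting material.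

Alternative 3: Ring B is again built, by cutting b1–b2, b3–b4 and b4–b5. The zerovalent chromium carbene complex A8, (CO)5Cr=C(OAr)(C(SiMe3)=CH2) with Ar the aryl group of 11, would combine with ethynyltrimethylsilane A9 and one carbonyl ligand in a Dötz benzannulation. The product would be the 4-aryloxyphenol A7, silylated at b3 and b6.
- Merits: the ether oxygen is the carbene heteroatom, so no aryl C–O coupling is needed. The silyl groups mark b3 and b6 for ipso bromodesilylation, and the free hydroxyl directs b5.
- Weak points: aryloxycarbene complexes of a hindered, electron-poor phenol such as 11 are hard to prepare and more labile than alkoxy analogues, and the metal is stoichiometric. The usual oxidative work-up that strips chromium from the new arene would turn a 4-aryloxyphenol such as A7 into a quinone with loss of the ether. The silicon at b6, meta to the hydroxyl, would be replaced more slowly than the b5 hydrogen is brominated, so the three bromines would not arrive cleanly.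
- Comparison: this road is as untested on its substrate as the chosen one. It has a real advantage in that a silicon marker at b6 cannot be lost by elimination, as the b5 bromine can be in 15. The chosen plan answers with a metal-free key step from two simple aromatic building blocks and fewer steps after it.

Key step: step 7

Remark on the chemistry: 19 has no stereocentre, so no configuration has to be set or preserved; 1, 2, 9 and 12 are taken as purchased, the aryl anion 15 is drawn with a cesium counter-ion, and the position labels a1 to a6 and b1 to b6 of 19 are kept for the corresponding carbons of every intermediate.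

## Route

Step 1
Reactants: 1 2-bromoresorcinol; 2 benzyl bromide
Product: 3 3-(benzyloxy)-2-bromophenol
Conditions: 2 (1.0 equiv), K2CO3, acetone, reflux
Reagents that add atoms: none
Why: Williamson ether synthesis on a symmetrical diol; with one equivalent of 2 the mono-ether should predominate and is separable from recovered 1 and the bis-ether through its single acidic hydroxyl.

Step 2
Reactants: 3 3-(benzyloxy)-2-bromophenol
Product: 4 3-(benzyloxy)-2-bromophenyl N,N-diethylcarbamate
Conditions: Et2NCOCl, K2CO3, MeCN, reflux
Reagents that add atoms: N,N-diethylcarbamoyl chloride, CCN(CC)C(Cl)=O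
Why: O-carbamoylation of a phenoxide; the diethylcarbamate is the strongest oxygen-based director for the ortho-metalation that follows and is inert to amide bases at low temperature.

Step 3
Reactants: 4 3-(benzyloxy)-2-bromophenyl N,N-diethylcarbamate
Product: 6 3-(benzyloxy)-2-bromo-6-(trimethylsilyl)phenyl N,N-diethylcarbamate, via aryllithium 5 (not isolated)
Conditions: LiN(i-Pr)2, Me3SiCl (in situ), THF, −78 °C
Reagents that add atoms: chlorotrimethylsilane, C[Si](C)(C)Cl
Why: Directed ortho-metalation with in situ silyl trapping; the b1 hydrogen is the only one ortho to the carbamate (the other ortho carbon, b5, bears bromine), the amide base does not exchange the bromine as an alkyllithium would, and immediate silylation of 5 should forestall the anionic ortho-Fries shift and bromine migration.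

Step 4
Reactants: 6 3-(benzyloxy)-2-bromo-6-(trimethylsilyl)phenyl N,N-diethylcarbamate
Product: 7 3-(benzyloxy)-2-bromo-6-(trimethylsilyl)phenol
Conditions: Cp2Zr(H)Cl, THF, rt; then H2O
Reagents that add atoms: none
Why: Reductive cleavage of an aryl O-carbamate by hydrozirconation of its carbonyl group, a method suited to hindered ortho-metalation products; aryl bromide, aryl silane and benzyl ether are inert to the zirconium hydride.

Step 5
Reactants: 7 3-(benzyloxy)-2-bromo-6-(trimethylsilyl)phenol
Product: 8 3-(benzyloxy)-2-bromo-6-(trimethylsilyl)phenyl trifluoromethanesulfonate
Conditions: Tf2O, pyridine, CH2Cl2, 0 °C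
Reagents that add atoms: trifluoromethanesulfonic anhydride, O=S(=O)(OS(=O)(=O)C(F)(F)F)C(F)(F)F
Why: O-sulfonylation of a phenol; the weak base leaves the ortho C–Si bond intact and gives the o-silylaryl triflate from which fluoride releases the aryne.

Step 6
Reactants: 9 2,5-dimethoxyphenol
Product: 11 2,4-dibromo-3,6-dimethoxyphenol, via 4-bromo-2,5-dimethoxyphenol 10 (not isolated)
Conditions: NBS (2.05 equiv), MeCN, 0 °C → rt
Reagents that add atoms: N-bromosuccinimide, O=C1CCC(=O)N1Br
Why: Electrophilic aromatic bromination; a3 (para to the hydroxyl) and then a5 (ortho to it) are each activated by the hydroxyl and by the a4 methoxy group, whereas a2 is activated by the a1 methoxy group only, so the second bromine should follow the hydroxyl.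

Step 7
Reactants: 8 3-(benzyloxy)-2-bromo-6-(trimethylsilyl)phenyl trifluoromethanesulfonate; 11 2,4-dibromo-3,6-dimethoxyphenol; 12 1,2-dibromotetrachloroethane
Product: 16 1-(4-benzyloxy-2,3-dibromophenoxy)-2,4-dibromo-3,6-dimethoxybenzene, via cesium phenoxide 13 (not isolated), via aryne 14 (not isolated), via arylcesium 15 (not isolated)
Conditions: 11 (1.5 equiv), Cs2CO3 (0.75 equiv), MeOH, rt; evaporate, dry (PhMe azeotrope); then 12 (5 equiv), CsF, 18-crown-6, THF, −30 °C; 8 added slowly; → 0 °C
Reagents that add atoms: none
Why: Proposed new method: fluoride attacks silicon of 8 and triflate leaves, giving aryne 14 with its triple bond between b1 and b6; the closest known reaction types are the fluoride-triggered O-arylation of phenols by o-silylaryl triflates and three-component aryne couplings in which a heteroatom nucleophile adds and the aryl anion is halogenated by a polyhaloalkane or perhaloarene, but the pairing of a phenoxide with a bromine donor has not been shown. Phenoxide 13 adds to b1 and the arylcesium 15 attacks a bromine of 12 in a halophilic substitution; the carbanion left behind loses bromide to give tetrachloroethene, so the transfer is irreversible. No ring closes and no stereocentre forms. Site selectivity requires oxygen at b1 and not b6: the b5 bromine makes b1 the more linear and more electrophilic aryne terminus and stabilises charge at b6 by induction, the benzyloxy group at b4, para to b1, points the same way, and b1 is the less hindered end. Chemoselectivity requires bromine capture to outrun loss of bromide from b5 of 15, which would give a second aryne; capture is bimolecular and nearly barrierless, so a five-fold excess of 12 at high concentration, slow addition of 8 and low temperature should favour it. Pre-formed, proton-free 13 in THF and not acetonitrile removes the competing protonation of 15. Addition to a strained triple bond is little affected by the three ortho substituents around the new ether, which is why the crowded junction is made here.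

Step 8
Reactants: 16 1-(4-benzyloxy-2,3-dibromophenoxy)-2,4-dibromo-3,6-dimethoxybenzene
Product: 17 2,3-dibromo-4-(2,4-dibromo-3,6-dimethoxyphenoxy)phenol
Conditions: BCl3, C6HMe5, CH2Cl2, −78 °C; then H2O
Reagents that add atoms: none
Why: Lewis-acid cleavage of an aryl benzyl ether with a cation scavenger; at −78 °C the benzyl–oxygen bond ionises while aryl methyl ethers, the diaryl ether and C–Br bonds should survive, and pentamethylbenzene intercepts the benzyl cation before it alkylates either ring; hydrogenolysis is excluded by the four bromines.

Step 9
Reactants: 17 2,3-dibromo-4-(2,4-dibromo-3,6-dimethoxyphenoxy)phenol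
Product: 18 2,3,6-tribromo-4-(2,4-dibromo-3,6-dimethoxyphenoxy)phenol
Conditions: NBS (1.0 equiv), i-Pr2NH (cat.), CH2Cl2, 0 °C
Reagents that add atoms: N-bromosuccinimide, O=C1CCC(=O)N1Br
Why: Amine-catalysed ortho-bromination of a phenol with NBS; b3 is the only free position ortho or para to the b4 hydroxyl, b2 is meta to it, and ring A is still methylated and far less activated than the free phenol ring, so it should be neither brominated nor oxidised.

Step 10
Reactants: 18 2,3,6-tribromo-4-(2,4-dibromo-3,6-dimethoxyphenoxy)phenol
Product: 19 3,5-dibromo-2-(2,3,5-tribromo-4-hydroxyphenoxy)benzene-1,4-diol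
Conditions: BBr3 (excess), CH2Cl2, −78 °C → rt; then degassed H2O
Reagents that add atoms: none
Why: Lewis-acid demethylation of aryl methyl ethers by bromide attack on the methyl group of the boron-complexed ether; the diaryl ether and aryl bromides are inert, and the step is placed last because the free hydroquinone is the only oxidation-prone form of ring A.

## Compound list

1 | 2-bromoresorcinol (2-bromobenzene-1,3-diol) | Oc1cccc(O)c1Br | starting material
2 | benzyl bromide | BrCc1ccccc1 | starting material
3 | 3-(benzyloxy)-2-bromophenol | Oc1cccc(OCc2ccccc2)c1Br | intermediate
4 | 3-(benzyloxy)-2-bromophenyl N,N-diethylcarbamate | CCN(CC)C(=O)Oc1cccc(OCc2ccccc2)c1Br | intermediate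
5 | 3-(benzyloxy)-2-bromo-6-lithiophenyl N,N-diethylcarbamate | [Li]c1ccc(OCc2ccccc2)c(Br)c1OC(=O)N(CC)CC | intermediate
6 | 3-(benzyloxy)-2-bromo-6-(trimethylsilyl)phenyl N,N-diethylcarbamate | CCN(CC)C(=O)Oc1c([Si](C)(C)C)ccc(OCc2ccccc2)c1Br | intermediate
7 | 3-(benzyloxy)-2-bromo-6-(trimethylsilyl)phenol | Oc1c([Si](C)(C)C)ccc(OCc2ccccc2)c1Br | intermediate
8 | 3-(benzyloxy)-2-bromo-6-(trimethylsilyl)phenyl trifluoromethanesulfonate | C[Si](C)(C)c1ccc(OCc2ccccc2)c(Br)c1OS(=O)(=O)C(F)(F)F | intermediate
9 | 2,5-dimethoxyphenol | COc1ccc(OC)c(O)c1 | starting material
10 | 4-bromo-2,5-dimethoxyphenol | COc1cc(Br)c(OC)cc1O | intermediate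
11 | 2,4-dibromo-3,6-dimethoxyphenol | COc1cc(Br)c(OC)c(Br)c1O | intermediate
12 | 1,2-dibromotetrachloroethane | BrC(Cl)(Cl)C(Cl)(Cl)Br | starting material
13 | cesium 2,4-dibromo-3,6-dimethoxyphenoxide | [Cs+].[O-]c1c(Br)c(OC)c(Br)cc1OC | intermediate
14 | 4-(benzyloxy)-3-bromobenzyne (1-(benzyloxy)-2-bromo-3,4-didehydrobenzene) | BrC1=C(OCc2ccccc2)C=CC#C1 | intermediate
15 | [3-(benzyloxy)-2-bromo-6-(2,4-dibromo-3,6-dimethoxyphenoxy)phenyl]cesium | [Cs]c1c(Br)c(OCc2ccccc2)ccc1Oc1c(OC)cc(Br)c(OC)c1Br | intermediate
16 | 1-(4-benzyloxy-2,3-dibromophenoxy)-2,4-dibromo-3,6-dimethoxybenzene | COc1cc(Br)c(OC)c(Br)c1Oc1ccc(OCc2ccccc2)c(Br)c1Br | intermediate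
17 | 2,3-dibromo-4-(2,4-dibromo-3,6-dimethoxyphenoxy)phenol | COc1cc(Br)c(OC)c(Br)c1Oc1ccc(O)c(Br)c1Br | intermediate
18 | 2,3,6-tribromo-4-(2,4-dibromo-3,6-dimethoxyphenoxy)phenol | COc1cc(Br)c(OC)c(Br)c1Oc1cc(Br)c(O)c(Br)c1Br | intermediate
19 | 3,5-dibromo-2-(2,3,5-tribromo-4-hydroxyphenoxy)benzene-1,4-diol | Oc1cc(Br)c(O)c(Br)c1Oc1cc(Br)c(O)c(Br)c1Br | target

## Step count and risks

Total step count: 10 (steps 1–5 to triflate 8, step 6 to phenol 11, steps 7–10 from the coupling to 19). Longest linear sequence: 9 steps (1, 2, 3, 4, 5, 7, 8, 9, 10).

**Step 7 (Proposed new method).** The most likely failure is loss of bromide from b5 of the aryl anion 15 before bromine transfer, which opens a second aryne and leads to unselective capture. An ortho-bromoaryl anion with a weakly bound counter-ion eliminates quickly, and only the concentration of 12 and the low temperature work against it. Protonation of 15 by traces of acid would give the ether without the b6 bromine, and slow background consumption of phenoxide 13 by the bromine donor is a further risk. The fallback relies on known chemistry, sets out from 11 and 2 and returns to the route at 16; both neighbouring bromines are taken from a purchased phenol and the ether is made by metal-free arylation with a diaryliodonium salt. Purchased 2,3-dibromophenol F1 is benzylated with 2 and K2CO3 to 1-(benzyloxy)-2,3-dibromobenzene F2. Iodination of F2 para to the ether oxygen with NIS and CF3CO2H gives 1-(benzyloxy)-2,3-dibromo-4-iodobenzene F3. Oxidation of F3 with mCPBA and TsOH to the trivalent iodine stage and condensation with 1,3,5-trimethoxybenzene gives (4-benzyloxy-2,3-dibromophenyl)(2,4,6-trimethoxyphenyl)iodonium 4-methylbenzenesulfonate F4. With the potassium phenoxide of 11 (KOt-Bu, THF), F4 should transfer its bromoaryl group to oxygen while the trimethoxyphenyl group stays on iodine, giving 16.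

**Step 3.** The most likely failures are incomplete lithiation beside the carbamate by the amide base, or scrambling of the b5 bromine by halophilic attack of aryllithium 5 on unreacted 4. The fallback sets out from 2 and returns to the route at 6; the C–Si bond is formed before the ring carries the b5 bromine, and that bromine is then placed between the two oxygens by metalation. Purchased 4-bromoresorcinol F5 is benzylated with 2 and K2CO3 at the hydroxyl remote from bromine to give, after chromatographic purification, 5-(benzyloxy)-2-bromophenol F6. O-Silylation of F6 with (Me3Si)2NH gives [5-(benzyloxy)-2-bromophenoxy]trimethylsilane F7. Treatment of F7 with n-BuLi at −78 °C effects bromine–lithium exchange and a retro-Brook silyl shift from oxygen to carbon, giving 5-(benzyloxy)-2-(trimethylsilyl)phenol F8. Carbamoylation of F8 with Et2NCOCl gives 5-(benzyloxy)-2-(trimethylsilyl)phenyl N,N-diethylcarbamate F9. Lithiation of F9 with s-BuLi/TMEDA at the position between the carbamate and benzyloxy groups, followed by quenching with 12, should give 6.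

**Step 4.** The most likely failure is sluggish hydrozirconation of a carbonyl group shielded by the ortho bromine and the ortho silyl group, with protodesilylation on forcing. The fallback sets out from 3 and returns to the route at 7; it uses a carbamate that leaves by elimination and not by reduction. Compound 3 and isopropyl isocyanate give 3-(benzyloxy)-2-bromophenyl N-isopropylcarbamate F10. After in situ N-silylation of F10 (Me3SiOTf, TMEDA), lithiation with LiN(i-Pr)2 in the presence of Me3SiCl as in step 3 and aqueous work-up give 3-(benzyloxy)-2-bromo-6-(trimethylsilyl)phenyl N-isopropylcarbamate F11. Et2NH and DBU in MeCN at 40 °C should then release 7 from F11 by elimination to isopropyl isocyanate, which the amine traps as a urea.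

**Step 6.** The most likely failures are entry of the second bromine at a2 instead of a5, or oxidation of the electron-rich phenol by NBS. The fallback leaves 9 aside, sets out from a purchased phenol that already carries both bromines and returns to the route at 11; the hydroxyl is introduced last. Purchased 2,6-dibromo-4-methoxyphenol F12 is methylated (MeI, K2CO3) to 1,3-dibromo-2,5-dimethoxybenzene F13. In F13 both ring hydrogens are equivalent and lie between a bromine and a methoxy group. Lithiation of F13 with LiN(i-Pr)2 in the presence of B(Oi-Pr)3 at −78 °C and hydrolysis gives (2,4-dibromo-3,6-dimethoxyphenyl)boronic acid F14. Oxidation of F14 with H2O2/NaOH should give 11.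

## Further compounds

F1 | step 7 | 2,3-dibromophenol | Oc1cccc(Br)c1Br
F2 | step 7 | 1-(benzyloxy)-2,3-dibromobenzene | Brc1cccc(OCc2ccccc2)c1Br
F3 | step 7 | 1-(benzyloxy)-2,3-dibromo-4-iodobenzene | Ic1ccc(OCc2ccccc2)c(Br)c1Br
F4 | step 7 | (4-benzyloxy-2,3-dibromophenyl)(2,4,6-trimethoxyphenyl)iodonium 4-methylbenzenesulfonate | COc1cc(OC)c([I+]c2ccc(OCc3ccccc3)c(Br)c2Br)c(OC)c1.Cc1ccc(S([O-])(=O)=O)cc1
F5 | step 3 | 4-bromoresorcinol (4-bromobenzene-1,3-diol) | Oc1ccc(Br)c(O)c1
F6 | step 3 | 5-(benzyloxy)-2-bromophenol | Oc1cc(OCc2ccccc2)ccc1Br
F7 | step 3 | [5-(benzyloxy)-2-bromophenoxy]trimethylsilane | C[Si](C)(C)Oc1cc(OCc2ccccc2)ccc1Br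
F8 | step 3 | 5-(benzyloxy)-2-(trimethylsilyl)phenol | C[Si](C)(C)c1ccc(OCc2ccccc2)cc1O
F9 | step 3 | 5-(benzyloxy)-2-(trimethylsilyl)phenyl N,N-diethylcarbamate | CCN(CC)C(=O)Oc1cc(OCc2ccccc2)ccc1[Si](C)(C)C
F10 | step 4 | 3-(benzyloxy)-2-bromophenyl N-isopropylcarbamate | CC(C)NC(=O)Oc1cccc(OCc2ccccc2)c1Br
F11 | step 4 | 3-(benzyloxy)-2-bromo-6-(trimethylsilyl)phenyl N-isopropylcarbamate | CC(C)NC(=O)Oc1c([Si](C)(C)C)ccc(OCc2ccccc2)c1Br
F12 | step 6 | 2,6-dibromo-4-methoxyphenol | COc1cc(Br)c(O)c(Br)c1
F13 | step 6 | 1,3-dibromo-2,5-dimethoxybenzene | COc1cc(Br)c(OC)c(Br)c1
F14 | step 6 | (2,4-dibromo-3,6-dimethoxyphenyl)boronic acid | COc1cc(Br)c(OC)c(Br)c1B(O)O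
A1 | alternative 1 | trimethyl 6-(2,4-dibromo-3,6-dimethoxyphenoxy)-3-hydroxybenzene-1,2,4-tricarboxylate | COC(=O)c1cc(Oc2c(OC)cc(Br)c(OC)c2Br)c(C(=O)OC)c(C(=O)OC)c1O
A2 | alternative 1 | methyl 3-(2,4-dibromo-3,6-dimethoxyphenoxy)-4-(dimethylamino)-2-oxobut-3-enoate | COC(=O)C(=O)C(Oc1c(OC)cc(Br)c(OC)c1Br)=CN(C)C
A3 | alternative 1 | dimethyl 3-oxopentanedioate | COC(=O)CC(=O)CC(=O)OC
A4 | alternative 2 | 4-methoxy-3-(2,3,5-tribromo-4-methoxyphenoxy)phenol | COc1ccc(O)cc1Oc1cc(Br)c(OC)c(Br)c1Br
A5 | alternative 2 | 4-methoxy-3-(2,3,5-tribromo-4-methoxyphenoxy)-4-vinylcyclobut-2-en-1-one (racemic) | C=CC1(OC)C(Oc2cc(Br)c(OC)c(Br)c2Br)=CC1=O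
A6 | alternative 2 | 2,3,5-tribromo-4-methoxyphenol | COc1c(Br)cc(O)c(Br)c1Br
A7 | alternative 3 | 4-(2,4-dibromo-3,6-dimethoxyphenoxy)-2,5-bis(trimethylsilyl)phenol | Oc1cc([Si](C)(C)C)c(Oc2c(OC)cc(Br)c(OC)c2Br)cc1[Si](C)(C)C
A8 | alternative 3 | pentacarbonyl[(2,4-dibromo-3,6-dimethoxyphenoxy)(1-(trimethylsilyl)vinyl)carbene]chromium | C=C([Si](C)(C)C)C(Oc1c(OC)cc(Br)c(OC)c1Br)=[Cr](=C=O)(=C=O)(=C=O)(=C=O)=C=O
A9 | alternative 3 | ethynyltrimethylsilane | C#C[Si](C)(C)C
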